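**Retrosynthetic overview**

- The last bond is the ester C–O bond: tyrosol is acylated at its primary alcohol only, by a lipase, with docosanoic acid.
- The only ring is a para-disubstituted benzene with a mirror plane through C1 (bearing OH) and C4 (bearing the CH2CH2O chain). Ring bonds C1–C2 and C1–C6 are cut together, leaving a symmetric five-carbon C2–C6 unit as a Z,Z-1,5-dilithio-penta-1,4-diene and C1 as a carbonate carbonyl.
- The dilithio-diene comes from the (1Z,4Z)-1,5-dibromide, and this from a 3-substituted bis(silylalkyne) by bromodesilylation and diimide syn-reduction.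
- The skipped diyne comes from ethyl formate and two silylacetylides. Its C3–CH2 bond is made by a Nicholas reaction of the cobalt-complexed diynol with a ketene silyl acetal, which replaces an unassisted propargylic substitution.
- Ring order: one ring, closed in step 8.

Key step: step 8

Remark: the target has no stereocentre; the only stereochemical element in the route is the Z geometry of both bromoalkenes in 13, set in step 7.

**Step 1**
Reactants: 1 ethyl formate; 2 trimethylsilylacetylene
Product: 5 1,5-bis(trimethylsilyl)penta-1,4-diyn-3-ol, via lithium (trimethylsilyl)acetylide 3 (not isolated), via 3-(trimethylsilyl)prop-2-ynal 4 (not isolated)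
Conditions: 2 (2.1 equiv), n-BuLi (2.05 equiv), THF, −78 °C; then 1 (1.0 equiv), −78 → 0 °C; aq. NH4Cl
Reagents that add atoms: none
Why: Twofold addition of a lithium acetylide to a formate ester (acyl substitution to ynal 4, then 1,2-addition) is the standard entry to symmetrical 1,4-diyn-3-ols, and C3 is not stereogenic because it carries two identical alkynyl groups.

**Step 2**
Reactants: 5 1,5-bis(trimethylsilyl)penta-1,4-diyn-3-ol; 6 1-(tert-butyldimethylsilyloxy)-1-methoxyethene
Product: 8 bis(hexacarbonyldicobalt) complex of methyl 5-(trimethylsilyl)-3-[(trimethylsilyl)ethynyl]pent-4-ynoate (each C≡C bridging one Co2(CO)6 unit), via bis(hexacarbonyldicobalt)-complexed diynol 7 (not isolated)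
Conditions: Co2(CO)8 (2.2 equiv), CH2Cl2, rt; then 6 (2 equiv), BF3·OEt2, −78 → 0 °C; aq. NaHCO3
Reagents that add atoms: dicobalt octacarbonyl, O=C=[Co](=C=O)(=C=O)(=C=O)[Co](=C=O)(=C=O)(=C=O)=C=O
Why: Nicholas reaction: with each C≡C held as a Co2(CO)6 cluster, BF3 ionises the C3–OH to a cluster-stabilised propargylic cation that the ketene silyl acetal should capture only at C3 (no allene pathway), forming the C3–CH2 bond while BF3 is returned when the silyl group passes to the departing hydroxide.

**Step 3**
Reactants: 8 bis(hexacarbonyldicobalt) complex of the diyne ester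
Product: 9 methyl 5-(trimethylsilyl)-3-[(trimethylsilyl)ethynyl]pent-4-ynoate
Conditions: (NH4)2Ce(NO3)6 (10 equiv), acetone, −78 → 0 °C
Reagents that add atoms: none
Why: Oxidative decomplexation: tetravalent cerium oxidises the zerovalent cobalt of both clusters to divalent cobalt, which releases CO and the two free alkynes and leaves the ester and the C–Si bonds untouched.

**Step 4**
Reactants: 9 methyl 5-(trimethylsilyl)-3-[(trimethylsilyl)ethynyl]pent-4-ynoate
Product: 10 5-(trimethylsilyl)-3-[(trimethylsilyl)ethynyl]pent-4-yn-1-ol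
Conditions: i-Bu2AlH (2.5 equiv), CH2Cl2, −78 → 0 °C; aq. potassium sodium tartrate
Reagents that add atoms: none
Why: Hydride reduction of the methyl ester to the primary alcohol proceeds at low temperature, where silylalkynes are not hydroaluminated and the non-basic reagent leaves the doubly propargylic C–H alone.

**Step 5**
Reactants: 10 5-(trimethylsilyl)-3-[(trimethylsilyl)ethynyl]pent-4-yn-1-ol
Product: 11 tert-butyldimethyl({5-(trimethylsilyl)-3-[(trimethylsilyl)ethynyl]pent-4-yn-1-yl}oxy)silane
Conditions: TBSCl (1.2 equiv), imidazole (2.2 equiv), CH2Cl2, rt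
Reagents that add atoms: tert-butyldimethylsilyl chloride, CC(C)(C)[Si](C)(C)Cl
Why: Imidazole-mediated silylation of a primary alcohol gives a silyl ether that withstands t-BuLi at −78 °C in step 8.

**Step 6**
Reactants: 11 bis(trimethylsilyl) diyne silyl ether
Product: 12 {[5-bromo-3-(bromoethynyl)pent-4-yn-1-yl]oxy}(tert-butyl)dimethylsilane
Conditions: NBS (2.4 equiv), AgNO3 (0.2 equiv), acetone, rt, dark
Reagents that add atoms: N-bromosuccinimide, O=C1CCC(=O)N1Br
Why: Silver-catalysed bromodesilylation: AgNO3 activates each alkynyl C–SiMe3 bond toward ipso-substitution by electrophilic bromine under neutral conditions, so the bulkier O–Si ether and the C3–H stay in place.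

**Step 7**
Reactants: 12 bis(bromoalkyne)
Product: 13 (1Z,4Z)-1,5-dibromo-3-[2-(tert-butyldimethylsilyloxy)ethyl]penta-1,4-diene
Conditions: 2-nitrobenzenesulfonylhydrazide (6 equiv), Et3N, THF/i-PrOH, rt
Reagents that add atoms: none
Why: Diimide reduction: HN=NH released from the sulfonylhydrazide delivers both hydrogens to one face of each C≡C through a cyclic transition state, so each bromoalkyne should give the (Z)-bromoalkene, which is reduced far more slowly than the bromoalkyne.

**Step 8**
Reactants: 13 (1Z,4Z)-1,5-dibromo-3-[2-(tert-butyldimethylsilyloxy)ethyl]penta-1,4-diene; 14 dibenzyl carbonate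
Product: 18 4-[2-(tert-butyldimethylsilyloxy)ethyl]phenol, via (1Z,4Z)-1,5-dilithio-diene 15 (not isolated), via lithio benzyl dienoate 16 (not isolated), via cyclohexa-2,5-dienone 17 (not isolated)
Conditions: t-BuLi (4.2 equiv), Et2O, −78 °C; then 14 (1.0 equiv), −78 °C → rt; aq. NH4Cl
Reagents that add atoms: none
Why: Two bromine–lithium exchanges (two t-BuLi per C–Br, the second destroying t-BuBr) give the Z,Z-dilithio-diene 15 with retention at both alkenes; one vinyllithium adds to the carbonate carbonyl and loss of benzyl oxide leaves benzyl dienoate 16 (bond C1–C2), whose ester carbonyl is attacked by the second vinyllithium to form C1–C6, and loss of the second benzyl oxide gives dienone 17. The closest known reaction type is the formal [5+1] annulation of 1,5-dilithio-1,4-dienes with carbonate esters to phenols, a double nucleophilic acyl substitution. The one ring closes in the 6-exo-trig mode, the attacked C=O being exocyclic to the forming six-membered ring, and the Z geometry of both alkenes holds the C–Li terminus next to the ester. No stereocentre is created, since C4 of 17 lies on the mirror plane of the ring and its hydrogen is removed by benzyl oxide to give the phenoxide, so aromatisation needs no oxidant. The step needs retention of both Z alkenes, exchange faster than anti-dehydrobromination or removal of the doubly allylic C3–H, and cyclisation faster than intermolecular acylation; these rest on the configurational stability of vinyllithiums at −78 °C, the speed of t-BuLi exchange at that temperature, and the intramolecular second acylation with only one equivalent of carbonate.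

**Step 9**
Reactants: 18 4-[2-(tert-butyldimethylsilyloxy)ethyl]phenol
Product: 19 4-(2-hydroxyethyl)phenol (tyrosol)
Conditions: HCl (cat., 1% in MeOH), 0 °C → rt
Reagents that add atoms: none
Why: Acid-catalysed methanolysis of a primary silyl ether (solvolytic desilylation) frees the alcohol, and the phenol is inert to these conditions.

**Step 10**
Reactants: 19 4-(2-hydroxyethyl)phenol; 20 docosanoic acid
Product: 21 2-(4-hydroxyphenyl)ethyl docosanoate
Conditions: 20 (1.5 equiv), immobilised Candida antarctica lipase B (Novozym 435), 4 Å molecular sieves, 2-methyl-2-butanol, 60 °C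
Reagents that add atoms: none
Why: Lipase-catalysed esterification: the acyl-enzyme of Candida antarctica lipase B is transferred to the primary aliphatic alcohol but not to the phenol, so only the CH2OH should be acylated while the sieves remove water and the tertiary alcohol solvent is not a substrate.

**Compound list**

1 | ethyl formate | CCOC=O | starting material
2 | trimethylsilylacetylene | C#C[Si](C)(C)C | starting material
3 | lithium (trimethylsilyl)acetylide | [Li]C#C[Si](C)(C)C | intermediate
4 | 3-(trimethylsilyl)prop-2-ynal | O=CC#C[Si](C)(C)C | intermediate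
5 | 1,5-bis(trimethylsilyl)penta-1,4-diyn-3-ol | C[Si](C)(C)C#CC(O)C#C[Si](C)(C)C | intermediate
6 | 1-(tert-butyldimethylsilyloxy)-1-methoxyethene | C=C(OC)O[Si](C)(C)C(C)(C)C | starting material
7 | bis(hexacarbonyldicobalt) complex of 1,5-bis(trimethylsilyl)penta-1,4-diyn-3-ol (each C≡C bridging one Co2(CO)6 unit) | C[Si](C)(C)C12C3(C(O)C45C6([Si](C)(C)C)[Co]4(=C=O)(=C=O)(=C=O)[Co]56(=C=O)(=C=O)=C=O)[Co]1(=C=O)(=C=O)(=C=O)[Co]23(=C=O)(=C=O)=C=O | intermediate
8 | bis(hexacarbonyldicobalt) complex of methyl 5-(trimethylsilyl)-3-[(trimethylsilyl)ethynyl]pent-4-ynoate (each C≡C bridging one Co2(CO)6 unit) | C[Si](C)(C)C12C3(C(CC(=O)OC)C45C6([Si](C)(C)C)[Co]4(=C=O)(=C=O)(=C=O)[Co]56(=C=O)(=C=O)=C=O)[Co]1(=C=O)(=C=O)(=C=O)[Co]23(=C=O)(=C=O)=C=O | intermediate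
9 | methyl 5-(trimethylsilyl)-3-[(trimethylsilyl)ethynyl]pent-4-ynoate | COC(=O)CC(C#C[Si](C)(C)C)C#C[Si](C)(C)C | intermediate
10 | 5-(trimethylsilyl)-3-[(trimethylsilyl)ethynyl]pent-4-yn-1-ol | OCCC(C#C[Si](C)(C)C)C#C[Si](C)(C)C | intermediate
11 | tert-butyldimethyl({5-(trimethylsilyl)-3-[(trimethylsilyl)ethynyl]pent-4-yn-1-yl}oxy)silane | CC(C)(C)[Si](C)(C)OCCC(C#C[Si](C)(C)C)C#C[Si](C)(C)C | intermediate
12 | {[5-bromo-3-(bromoethynyl)pent-4-yn-1-yl]oxy}(tert-butyl)dimethylsilane | CC(C)(C)[Si](C)(C)OCCC(C#CBr)C#CBr | intermediate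
13 | (1Z,4Z)-1,5-dibromo-3-[2-(tert-butyldimethylsilyloxy)ethyl]penta-1,4-diene | Br/C=C\C(CCO[Si](C)(C)C(C)(C)C)/C=C\Br | intermediate
14 | dibenzyl carbonate | O=C(OCc1ccccc1)OCc1ccccc1 | starting material
15 | (1Z,4Z)-1,5-dilithio-3-[2-(tert-butyldimethylsilyloxy)ethyl]penta-1,4-diene | [Li]/C=C\C(CCO[Si](C)(C)C(C)(C)C)/C=C\[Li] | intermediate
16 | benzyl (2Z,5Z)-6-lithio-4-[2-(tert-butyldimethylsilyloxy)ethyl]hexa-2,5-dienoate | [Li]/C=C\C(CCO[Si](C)(C)C(C)(C)C)/C=C\C(=O)OCc1ccccc1 | intermediate
17 | 4-[2-(tert-butyldimethylsilyloxy)ethyl]cyclohexa-2,5-dien-1-one | O=C1C=CC(CCO[Si](C)(C)C(C)(C)C)C=C1 | intermediate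
18 | 4-[2-(tert-butyldimethylsilyloxy)ethyl]phenol | CC(C)(C)[Si](C)(C)OCCc1ccc(O)cc1 | intermediate
19 | 4-(2-hydroxyethyl)phenol (tyrosol) | OCCc1ccc(O)cc1 | intermediate
20 | docosanoic acid | CCCCCCCCCCCCCCCCCCCCCC(=O)O | starting material
21 | 2-(4-hydroxyphenyl)ethyl docosanoate | CCCCCCCCCCCCCCCCCCCCCC(=O)OCCc1ccc(O)cc1 | target

**Step count**

Total steps: 10. Longest linear sequence: 10 steps (from 1 and 2 to 21).

**Steps most likely to fail**

1. Step 8. The risks are anti-dehydrobromination of the Z-bromoalkenes by t-BuLi before exchange, quenching of a vinyllithium by proton transfer from the doubly allylic C3–H, and intermolecular acylation giving oligomers in place of ring closure. The fallback makes the same dianion without halide or t-BuLi, from a ring that fixes both Z alkenes. It sets out from 11: methanolysis of both C–SiMe3 bonds (K2CO3, MeOH, 0 °C) would give the terminal diyne tert-butyl[(3-ethynylpent-4-yn-1-yl)oxy]dimethylsilane F1. Radical double hydrostannation with Bu2SnH2 (AIBN, heptane, reflux) would close the stannacycle 1,1-dibutyl-4-[2-(tert-butyldimethylsilyloxy)ethyl]-1,4-dihydrostannine F2. Tin–lithium exchange with n-BuLi (2 equiv, THF, −78 °C) would release dilithio-diene 15, and addition of 14 would bring the route back at 18.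

2. Step 7. The risks are reduction running on to the saturated bromide, one alkyne staying unreduced, and reductive loss of bromine, which would give mixtures that are hard to separate. The fallback replaces hydrogen transfer by a stoichiometric hydrometalation that can add only once to each alkyne. It sets out from 12: syn-hydroboration with dicyclohexylborane (2.1 equiv, THF, 0 °C) would give the bis(alkenylborane) (1Z,4Z)-1,5-dibromo-1,5-bis(dicyclohexylboryl)-3-[2-(tert-butyldimethylsilyloxy)ethyl]penta-1,4-diene F3. Protonolysis of both C–B bonds with acetic acid, with retention, would come back to the route at 13.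

3. Step 2. The risks are slow capture of the crowded cation flanked by two clusters, with dimerisation or elimination of the cation, and hydrolysis of the ketene silyl acetal. The fallback forms the C3–CH2 bond by conjugate addition and needs no cobalt, so it also replaces step 3.
   - It sets out from 2: lithiation to 3 and formylation with DMF would give aldehyde 4, here isolated.
   - Knoevenagel condensation of 4 with 2,2-dimethyl-1,3-dioxane-4,6-dione would give the alkylidene compound 2,2-dimethyl-5-[3-(trimethylsilyl)prop-2-yn-1-ylidene]-1,3-dioxane-4,6-dione F4.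
   - The Grignard reagent [(trimethylsilyl)ethynyl]magnesium bromide F5 (from 2 and EtMgBr) would add 1,4 to F4 to give 5-[1,5-bis(trimethylsilyl)penta-1,4-diyn-3-yl]-2,2-dimethyl-1,3-dioxane-4,6-dione F6.
   - Heating F6 in MeOH/pyridine with Cu powder would open the ring to the half-ester 2-(methoxycarbonyl)-5-(trimethylsilyl)-3-[(trimethylsilyl)ethynyl]pent-4-ynoic acid F7, whose decarboxylation would come back to the route at 9.

**Further compounds**

F1 | step 8 | tert-butyl[(3-ethynylpent-4-yn-1-yl)oxy]dimethylsilane | C#CC(CCO[Si](C)(C)C(C)(C)C)C#C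
F2 | step 8 | 1,1-dibutyl-4-[2-(tert-butyldimethylsilyloxy)ethyl]-1,4-dihydrostannine | CCCC[Sn]1(CCCC)C=CC(CCO[Si](C)(C)C(C)(C)C)C=C1
F3 | step 7 | (1Z,4Z)-1,5-dibromo-1,5-bis(dicyclohexylboryl)-3-[2-(tert-butyldimethylsilyloxy)ethyl]penta-1,4-diene | Br/C(B(C1CCCCC1)C1CCCCC1)=C\C(CCO[Si](C)(C)C(C)(C)C)/C=C(\Br)B(C1CCCCC1)C1CCCCC1
F4 | step 2 | 2,2-dimethyl-5-[3-(trimethylsilyl)prop-2-yn-1-ylidene]-1,3-dioxane-4,6-dione | CC1(C)OC(=O)C(=CC#C[Si](C)(C)C)C(=O)O1
F5 | step 2 | [(trimethylsilyl)ethynyl]magnesium bromide | C[Si](C)(C)C#C[Mg]Br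
F6 | step 2 | 5-[1,5-bis(trimethylsilyl)penta-1,4-diyn-3-yl]-2,2-dimethyl-1,3-dioxane-4,6-dione | CC1(C)OC(=O)C(C(C#C[Si](C)(C)C)C#C[Si](C)(C)C)C(=O)O1
F7 | step 2 | 2-(methoxycarbonyl)-5-(trimethylsilyl)-3-[(trimethylsilyl)ethynyl]pent-4-ynoic acid | COC(=O)C(C(=O)O)C(C#C[Si](C)(C)C)C#C[Si](C)(C)C
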